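Assumption: the target is taken as the free hydrogen sulfate exactly as drawn; it is released from its pyridinium salt by proton exchange in the last step.

**Retrosynthetic overview**
- The sulfate comes from the primary alcohol (desilylation, then O-sulfation). Ring B is closed last by intramolecular aldol condensation of a 1,5-diketone whose methyl ketone comes from Wacker oxidation of an allyl group.
- The quaternary carbon is made by axial alkylation of a conformationally anchored ring-A ketone enolate with a chiral primary iodide (methyl first, side chain second).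
- Ring A is not built but bought as (R)-pulegone, which supplies the methyl stereocentre, the ketone and the future gem-dimethyl carbon; Sakurai allylation plus base equilibration set the ring-fusion CH.
- The iodide comes from copper-catalysed asymmetric allylic alkylation of a silyloxybutenyl bromide with 3-(furan-3-yl)propyl Grignard, then hydrozirconation–iodination.
- Ring order: ring A (chiral pool) first, ring B last.

**Route**

Step 1
Reactants: 1 3-bromofuran; 2 oxetane
Product: 4 3-(furan-3-yl)propan-1-ol, via furan-3-yllithium 3 (not isolated)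
Conditions: n-BuLi, THF, −78 °C; then 2, BF3·OEt2, −78 °C
Reagents that add atoms: none
Why: Bromine–lithium exchange at −78 °C gives the 3-lithiofuran without migration to C-2, and SN2 ring opening of BF3-activated oxetane appends the three-carbon alcohol.

Step 2
Reactants: 4 3-(furan-3-yl)propan-1-ol
Product: 5 3-(3-bromopropyl)furan
Conditions: CBr4, PPh3, CH2Cl2, 0 °C
Reagents that add atoms: tetrabromomethane, BrC(Br)(Br)Br
Why: The Appel reaction converts the primary alcohol into the bromide under essentially neutral conditions that the acid-sensitive furan tolerates.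

Step 3
Reactants: 6 methyl (2E)-4-bromobut-2-enoate
Product: 7 (2E)-4-bromobut-2-en-1-ol
Conditions: i-Bu2AlH (2.2 equiv), CH2Cl2, −78 °C; aq. potassium sodium tartrate
Reagents that add atoms: none
Why: Low-temperature 1,2-reduction of the enoate by the aluminium hydride gives the allylic alcohol and leaves the allylic bromide and the E double bond untouched.

Step 4
Reactants: 7 (2E)-4-bromobut-2-en-1-ol
Product: 8 tert-butyl{[(2E)-4-bromobut-2-en-1-yl]oxy}diphenylsilane
Conditions: TBDPSCl, imidazole, CH2Cl2, 0 °C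
Reagents that add atoms: tert-butyl(chloro)diphenylsilane, CC(C)(C)[Si](Cl)(c1ccccc1)c1ccccc1
Why: Imidazole-promoted O-silylation gives a primary silyl ether that withstands Grignard, amide-base and Wacker conditions and is removed by fluoride at the end.

Step 5
Reactants: 5 3-(3-bromopropyl)furan; 8 tert-butyl{[(2E)-4-bromobut-2-en-1-yl]oxy}diphenylsilane
Product: 10 tert-butyl({(2S)-2-[3-(furan-3-yl)propyl]but-3-en-1-yl}oxy)diphenylsilane, via 3-(furan-3-yl)propylmagnesium bromide 9 (not isolated)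
Conditions: Mg, Et2O, rt (5 to 9); then slow addition of 9 to 8, CuBr·SMe2 (3 mol %), (R,Rp)-TaniaPhos (3.6 mol %), CH2Cl2, −78 °C
Reagents that add atoms: none
Why: Copper-catalysed asymmetric allylic alkylation (SN2′) delivers the alkyl group to the γ-carbon, giving the branched terminal alkene and setting the side-chain stereocentre (S) under ligand control (the antipodal ligand is used if the sense of induction proves opposite).

Step 6
Reactants: 10 tert-butyl({(2S)-2-[3-(furan-3-yl)propyl]but-3-en-1-yl}oxy)diphenylsilane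
Product: 12 tert-butyl{[(2S)-5-(furan-3-yl)-2-(2-iodoethyl)pentyl]oxy}diphenylsilane, via alkylzirconocene chloride 11 (not isolated)
Conditions: Cp2Zr(H)Cl, THF, rt; then I2, 0 °C
Reagents that add atoms: iodine, II
Why: Hydrozirconation places zirconium on the terminal carbon for steric reasons and iodinolysis of the C–Zr bond gives the primary iodide without touching the adjacent stereocentre.

Step 7
Reactants: 13 (R)-pulegone; 14 allyltrimethylsilane
Product: 17 (2S,5R)-5-methyl-2-(2-methylpent-4-en-2-yl)cyclohexan-1-one, via trichlorotitanium enolate 15 (not isolated), via (2R,5R)-epimer 16 (not isolated)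
Conditions: TiCl4, CH2Cl2, −78 °C; aq. NaHCO3; then KOH, EtOH, reflux; chromatography
Reagents that add atoms: none
Why: Hosomi–Sakurai conjugate allylation builds the quaternary gem-dimethyl carbon on the isopropylidene terminus, and base equilibration (expected about 6:1, by analogy with other 8-substituted menthones) puts the new tert-alkyl group equatorial and trans to the chiral-pool methyl, which fixes the future ring-fusion carbon as S.

Step 8
Reactants: 17 (2S,5R)-5-methyl-2-(2-methylpent-4-en-2-yl)cyclohexan-1-one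
Product: 20 (2S,3R,6S)-2,3-dimethyl-6-(2-methylpent-4-en-2-yl)cyclohexan-1-one, via lithium enolate 18 (not isolated), via (2R,3R,6S)-epimer 19 (not isolated)
Conditions: LiN(i-Pr)2, THF, −78 °C; MeI, −78 → 0 °C; then NaOMe, MeOH, rt
Reagents that add atoms: iodomethane, CI
Why: Kinetic enolisation occurs at the CH2 flank (the other α-hydrogen sits next to the quaternary carbon), and enolate methylation followed by mild methoxide equilibration of that carbon alone gives the all-equatorial ketone with an axial α-hydrogen for step 9; this centre is set definitively in step 9.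

Step 9
Reactants: 20 (2S,3R,6S)-2,3-dimethyl-6-(2-methylpent-4-en-2-yl)cyclohexan-1-one; 12 tert-butyl{[(2S)-5-(furan-3-yl)-2-(2-iodoethyl)pentyl]oxy}diphenylsilane
Product: 22 (2R,3R,6S)-2-[(3S)-3-({[tert-butyl(diphenyl)silyl]oxy}methyl)-6-(furan-3-yl)hexyl]-2,3-dimethyl-6-(2-methylpent-4-en-2-yl)cyclohexan-1-one, via lithium enolate 21 (not isolated)
Conditions: LiN(i-Pr)2, THF, −78 → 0 °C; then 12, HMPA, −78 °C → rt
Reagents that add atoms: none
Why: In this SN2 enolate alkylation the base removes the axial hydrogen at the methyl-bearing carbon (far more accessible than the neopentyl one), and the iodide attacks the enolate, anchored by the pseudo-equatorial tert-alkyl and methyl groups, along the axial chair-like trajectory, so the chain ends up cis to the neighbouring ring methyl and the two ring methyls trans (quaternary carbon R).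

Step 10
Reactants: 22 (2R,3R,6S)-2-[(3S)-3-({[tert-butyl(diphenyl)silyl]oxy}methyl)-6-(furan-3-yl)hexyl]-2,3-dimethyl-6-(2-methylpent-4-en-2-yl)cyclohexan-1-one
Product: 23 (2R,3R,6S)-2-[(3S)-3-({[tert-butyl(diphenyl)silyl]oxy}methyl)-6-(furan-3-yl)hexyl]-2,3-dimethyl-6-(2-methyl-4-oxopentan-2-yl)cyclohexan-1-one
Conditions: PdCl2 (10 mol %), CuCl, O2 (1 atm), DMF–H2O 7:1, rt
Reagents that add atoms: water, O
Why: Tsuji–Wacker oxidation turns the terminal alkene into the methyl ketone with Markovnikov selectivity (overall alkene + ½ O2 → ketone, nothing else formed) under near-neutral conditions that do not enolise the hindered ring ketone.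

Step 11
Reactants: 23 (2R,3R,6S)-2-[(3S)-3-({[tert-butyl(diphenyl)silyl]oxy}methyl)-6-(furan-3-yl)hexyl]-2,3-dimethyl-6-(2-methyl-4-oxopentan-2-yl)cyclohexan-1-one
Product: 27 (4aS,7R,8R)-8-[(3S)-3-({[tert-butyl(diphenyl)silyl]oxy}methyl)-6-(furan-3-yl)hexyl]-4,4,7,8-tetramethyl-4,4a,5,6,7,8-hexahydronaphthalen-2(3H)-one, via lithium enolate 24 (not isolated), via lithium aldolate 25 (not isolated), via tertiary acetate 26 (not isolated)
Conditions: LiN(i-Pr)2 (1.05 equiv), THF, −78 → −20 °C; Ac2O, −20 °C → rt; DBU, rt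
Reagents that add atoms: none
Why: Kinetic deprotonation of the methyl ketone CH3, intramolecular aldol addition to the ring ketone (six-membered, helped by the gem-dimethyl group), O-acetylation and E1cB elimination give the conjugated enone without ever enolising the ring-fusion CH, so its configuration (S) is carried through unchanged.

Step 12
Reactants: 27 (4aS,7R,8R)-8-[(3S)-3-({[tert-butyl(diphenyl)silyl]oxy}methyl)-6-(furan-3-yl)hexyl]-4,4,7,8-tetramethyl-4,4a,5,6,7,8-hexahydronaphthalen-2(3H)-one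
Product: 28 (4aS,7R,8R)-8-[(3S)-6-(furan-3-yl)-3-(hydroxymethyl)hexyl]-4,4,7,8-tetramethyl-4,4a,5,6,7,8-hexahydronaphthalen-2(3H)-one
Conditions: Bu4NF, AcOH, THF, rt
Reagents that add atoms: none
Why: Fluoride-mediated desilylation cleaves the Si–O bond, and the acetic acid buffer keeps the medium too weakly basic to epimerise the γ-position of the enone.

Step 13
Reactants: 28 (4aS,7R,8R)-8-[(3S)-6-(furan-3-yl)-3-(hydroxymethyl)hexyl]-4,4,7,8-tetramethyl-4,4a,5,6,7,8-hexahydronaphthalen-2(3H)-one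
Product: 30 (2S)-5-(furan-3-yl)-2-{2-[(1R,2R,4aS)-1,2,5,5-tetramethyl-7-oxo-1,2,3,4,4a,5,6,7-octahydronaphthalen-1-yl]ethyl}pentyl hydrogen sulfate, via pyridinium sulfate 29 (not isolated)
Conditions: SO3·pyridine, pyridine, 0 °C → rt; then cation-exchange resin (H+ form), MeOH–H2O, 0 °C
Reagents that add atoms: sulfur trioxide–pyridine complex, O=S(=O)=O.c1ccncc1
Why: O-Sulfation of the primary alcohol by the sulfur trioxide complex is much faster than attack on the enone or the furan, and proton exchange of the pyridinium salt gives the hydrogen sulfate without touching any stereocentre.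

**Compound list**

1 | 3-bromofuran | Brc1ccoc1 | starting material
2 | oxetane | C1COC1 | starting material
3 | furan-3-yllithium | [Li]c1ccoc1 | intermediate
4 | 3-(furan-3-yl)propan-1-ol | OCCCc1ccoc1 | intermediate
5 | 3-(3-bromopropyl)furan | BrCCCc1ccoc1 | intermediate
6 | methyl (2E)-4-bromobut-2-enoate | COC(=O)/C=C/CBr | starting material
7 | (2E)-4-bromobut-2-en-1-ol | OC/C=C/CBr | intermediate
8 | tert-butyl{[(2E)-4-bromobut-2-en-1-yl]oxy}diphenylsilane | BrC/C=C/CO[Si](c1ccccc1)(c1ccccc1)C(C)(C)C | intermediate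
9 | 3-(furan-3-yl)propylmagnesium bromide | Br[Mg]CCCc1ccoc1 | intermediate
10 | tert-butyl({(2S)-2-[3-(furan-3-yl)propyl]but-3-en-1-yl}oxy)diphenylsilane | C=C[C@H](CCCc1ccoc1)CO[Si](c1ccccc1)(c1ccccc1)C(C)(C)C | intermediate
11 | chlorobis(cyclopentadienyl){(3S)-3-[(tert-butyldiphenylsilyloxy)methyl]-6-(furan-3-yl)hexyl}zirconium | Cl[Zr](CC[C@H](CCCc1ccoc1)CO[Si](c1ccccc1)(c1ccccc1)C(C)(C)C)(C1C=CC=C1)C1C=CC=C1 | intermediate
12 | tert-butyl{[(2S)-5-(furan-3-yl)-2-(2-iodoethyl)pentyl]oxy}diphenylsilane | ICC[C@H](CCCc1ccoc1)CO[Si](c1ccccc1)(c1ccccc1)C(C)(C)C | intermediate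
13 | (R)-pulegone, (5R)-5-methyl-2-(propan-2-ylidene)cyclohexan-1-one | C[C@@H]1CCC(=C(C)C)C(=O)C1 | starting material
14 | allyltrimethylsilane | C=CC[Si](C)(C)C | starting material
15 | trichloro{[(5R)-5-methyl-2-(2-methylpent-4-en-2-yl)cyclohex-1-en-1-yl]oxy}titanium | C[C@@H]1CCC(C(C)(C)CC=C)=C(O[Ti](Cl)(Cl)Cl)C1 | intermediate
16 | (2R,5R)-5-methyl-2-(2-methylpent-4-en-2-yl)cyclohexan-1-one | C[C@@H]1CC[C@H](C(C)(C)CC=C)C(=O)C1 | intermediate
17 | (2S,5R)-5-methyl-2-(2-methylpent-4-en-2-yl)cyclohexan-1-one | C[C@@H]1CC[C@@H](C(C)(C)CC=C)C(=O)C1 | intermediate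
18 | lithium (3R,6S)-3-methyl-6-(2-methylpent-4-en-2-yl)cyclohex-1-en-1-olate | C[C@@H]1CC[C@@H](C(C)(C)CC=C)C([O-])=C1.[Li+] | intermediate
19 | (2R,3R,6S)-2,3-dimethyl-6-(2-methylpent-4-en-2-yl)cyclohexan-1-one | C[C@@H]1CC[C@@H](C(C)(C)CC=C)C(=O)[C@@H]1C | intermediate
20 | (2S,3R,6S)-2,3-dimethyl-6-(2-methylpent-4-en-2-yl)cyclohexan-1-one | C[C@@H]1CC[C@@H](C(C)(C)CC=C)C(=O)[C@H]1C | intermediate
21 | lithium (3R,6S)-2,3-dimethyl-6-(2-methylpent-4-en-2-yl)cyclohex-1-en-1-olate | C[C@@H]1CC[C@@H](C(C)(C)CC=C)C([O-])=C1C.[Li+] | intermediate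
22 | (2R,3R,6S)-2-[(3S)-3-({[tert-butyl(diphenyl)silyl]oxy}methyl)-6-(furan-3-yl)hexyl]-2,3-dimethyl-6-(2-methylpent-4-en-2-yl)cyclohexan-1-one | C[C@@H]1CC[C@@H](C(C)(C)CC=C)C(=O)[C@]1(C)CC[C@H](CCCc1ccoc1)CO[Si](c1ccccc1)(c1ccccc1)C(C)(C)C | intermediate
23 | (2R,3R,6S)-2-[(3S)-3-({[tert-butyl(diphenyl)silyl]oxy}methyl)-6-(furan-3-yl)hexyl]-2,3-dimethyl-6-(2-methyl-4-oxopentan-2-yl)cyclohexan-1-one | C[C@@H]1CC[C@@H](C(C)(C)CC(C)=O)C(=O)[C@]1(C)CC[C@H](CCCc1ccoc1)CO[Si](c1ccccc1)(c1ccccc1)C(C)(C)C | intermediate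
24 | lithium enolate of 23 at the methyl ketone (4-substituted 4-methylpent-1-en-2-olate) | C[C@@H]1CC[C@@H](C(C)(C)CC(=C)[O-])C(=O)[C@]1(C)CC[C@H](CCCc1ccoc1)CO[Si](c1ccccc1)(c1ccccc1)C(C)(C)C.[Li+] | intermediate
25 | lithium (4aS,7R,8R)-8-[(3S)-3-({[tert-butyl(diphenyl)silyl]oxy}methyl)-6-(furan-3-yl)hexyl]-4,4,7,8-tetramethyl-2-oxooctahydronaphthalen-8a(1H)-olate (8a configuration not defined) | C[C@@H]1CC[C@@H]2C([O-])(CC(=O)CC2(C)C)[C@]1(C)CC[C@H](CCCc1ccoc1)CO[Si](c1ccccc1)(c1ccccc1)C(C)(C)C.[Li+] | intermediate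
26 | (4aS,7R,8R)-8-[(3S)-3-({[tert-butyl(diphenyl)silyl]oxy}methyl)-6-(furan-3-yl)hexyl]-4,4,7,8-tetramethyl-2-oxooctahydronaphthalen-8a(1H)-yl acetate (8a configuration not defined) | C[C@@H]1CC[C@@H]2C(OC(C)=O)(CC(=O)CC2(C)C)[C@]1(C)CC[C@H](CCCc1ccoc1)CO[Si](c1ccccc1)(c1ccccc1)C(C)(C)C | intermediate
27 | (4aS,7R,8R)-8-[(3S)-3-({[tert-butyl(diphenyl)silyl]oxy}methyl)-6-(furan-3-yl)hexyl]-4,4,7,8-tetramethyl-4,4a,5,6,7,8-hexahydronaphthalen-2(3H)-one | C[C@@H]1CC[C@@H]2C(=CC(=O)CC2(C)C)[C@]1(C)CC[C@H](CCCc1ccoc1)CO[Si](c1ccccc1)(c1ccccc1)C(C)(C)C | intermediate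
28 | (4aS,7R,8R)-8-[(3S)-6-(furan-3-yl)-3-(hydroxymethyl)hexyl]-4,4,7,8-tetramethyl-4,4a,5,6,7,8-hexahydronaphthalen-2(3H)-one | C[C@@H]1CC[C@@H]2C(=CC(=O)CC2(C)C)[C@]1(C)CC[C@H](CCCc1ccoc1)CO | intermediate
29 | pyridinium (2S)-5-(furan-3-yl)-2-{2-[(1R,2R,4aS)-1,2,5,5-tetramethyl-7-oxo-1,2,3,4,4a,5,6,7-octahydronaphthalen-1-yl]ethyl}pentyl sulfate | C[C@@H]1CC[C@@H]2C(=CC(=O)CC2(C)C)[C@]1(C)CC[C@H](CCCc1ccoc1)COS(=O)(=O)[O-].c1cc[nH+]cc1 | intermediate
30 | (2S)-5-(furan-3-yl)-2-{2-[(1R,2R,4aS)-1,2,5,5-tetramethyl-7-oxo-1,2,3,4,4a,5,6,7-octahydronaphthalen-1-yl]ethyl}pentyl hydrogen sulfate (CNP0424620.3) | C[C@@H]1CC[C@@H]2C(=CC(=O)CC2(C)C)[C@]1(C)CC[C@H](CCCc1ccoc1)COS(=O)(=O)O | target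

**Summary**

Total step count: 13.
Longest linear sequence: 9 steps (steps 1, 2, 5, 6, 9, 10, 11, 12, 13).

The selectivities quoted (about 6:1 in step 7, axial attack in step 9, high ee in step 5) are estimates by analogy, not measured values. The minor side-chain enantiomer from step 5 becomes a diastereomer of 22 after step 9 and is removed there by chromatography.

**Three steps most likely to fail**

Step 9. A hindered, fully substituted enolate has to be alkylated with an unactivated primary iodide, and both the axial facial preference and the choice between the two tertiary α-hydrogens rest on conformational arguments. The fallback sets out from 13 and comes back to the route at 22; it changes the order of events so that the quaternary carbon is closed with MeI instead. Compound 13 is deprotonated at the ring CH2 next to the carbonyl (LiN(i-Pr)2, THF, −78 °C) and alkylated with 12 to give the alkylated pulegone F1. A second deprotonation and MeI, which enters anti to the neighbouring ring methyl on this unanchored dienolate, give the quaternary enone F2. Allylmagnesium bromide, CuBr·SMe2 and Me3SiCl (THF, −78 °C) add the allyl group to the isopropylidene carbon to give the silyl enol ether F3. Hydrolysis (dilute HCl, THF) gives 22 together with its C-6 epimer F4. The ring-fusion centre is then not under substrate control (roughly 1:1 expected), so 22 is separated by chromatography and the epimer is recycled with KOH in EtOH.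

Step 10. The furan may not survive PdCl2/CuCl/O2 (palladation or acid-promoted decomposition). The fallback sets out from 22 and comes back at 23 and replaces the palladium oxidation by radical hydration followed by alcohol oxidation. Mukaiyama hydration (Co(acac)2, PhSiH3, O2, i-PrOH, rt) gives the secondary alcohol F5 as a mixture of carbinol epimers, and Dess–Martin periodinane (CH2Cl2, NaHCO3, rt) then gives 23.

Step 11. The aldol addition has to reach a ketone flanked by a quaternary carbon and a tert-alkyl-bearing CH, the tertiary aldolate has to be acetylated, and any equilibrating base would endanger the ring-fusion centre. The fallback sets out from 22 (so it also bypasses step 10) and comes back at 27, closing ring B by metathesis instead of enolate chemistry. Vinylmagnesium bromide with anhydrous CeCl3 (THF, −78 → 0 °C) adds to the ring ketone to give the vinyl carbinol F6. Ring-closing metathesis with the second-generation Grubbs catalyst (CH2Cl2, 40 °C) gives the cyclohexenol F7. Oxidative 1,3-transposition of this tertiary allylic alcohol with pyridinium chlorochromate, [C5H5NH][CrO3Cl] (CH2Cl2, rt), gives 27.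

**Further compounds**

F1 | step 9 | (2S,3R)-2-[(3S)-3-({[tert-butyl(diphenyl)silyl]oxy}methyl)-6-(furan-3-yl)hexyl]-3-methyl-6-(propan-2-ylidene)cyclohexan-1-one | C[C@@H]1CCC(=C(C)C)C(=O)[C@H]1CC[C@H](CCCc1ccoc1)CO[Si](c1ccccc1)(c1ccccc1)C(C)(C)C
F2 | step 9 | (2R,3R)-2-[(3S)-3-({[tert-butyl(diphenyl)silyl]oxy}methyl)-6-(furan-3-yl)hexyl]-2,3-dimethyl-6-(propan-2-ylidene)cyclohexan-1-one | C[C@@H]1CCC(=C(C)C)C(=O)[C@]1(C)CC[C@H](CCCc1ccoc1)CO[Si](c1ccccc1)(c1ccccc1)C(C)(C)C
F3 | step 9 | {[(5R,6R)-6-[(3S)-3-({[tert-butyl(diphenyl)silyl]oxy}methyl)-6-(furan-3-yl)hexyl]-5,6-dimethyl-2-(2-methylpent-4-en-2-yl)cyclohex-1-en-1-yl]oxy}trimethylsilane | C[C@@H]1CCC(C(C)(C)CC=C)=C(O[Si](C)(C)C)[C@]1(C)CC[C@H](CCCc1ccoc1)CO[Si](c1ccccc1)(c1ccccc1)C(C)(C)C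
F4 | step 9 | (2R,3R,6R)-2-[(3S)-3-({[tert-butyl(diphenyl)silyl]oxy}methyl)-6-(furan-3-yl)hexyl]-2,3-dimethyl-6-(2-methylpent-4-en-2-yl)cyclohexan-1-one | C[C@@H]1CC[C@H](C(C)(C)CC=C)C(=O)[C@]1(C)CC[C@H](CCCc1ccoc1)CO[Si](c1ccccc1)(c1ccccc1)C(C)(C)C
F5 | step 10 | (2R,3R,6S)-2-[(3S)-3-({[tert-butyl(diphenyl)silyl]oxy}methyl)-6-(furan-3-yl)hexyl]-6-(4-hydroxy-2-methylpentan-2-yl)-2,3-dimethylcyclohexan-1-one | C[C@@H]1CC[C@@H](C(C)(C)CC(C)O)C(=O)[C@]1(C)CC[C@H](CCCc1ccoc1)CO[Si](c1ccccc1)(c1ccccc1)C(C)(C)C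
F6 | step 11 | (2R,3R,6S)-2-[(3S)-3-({[tert-butyl(diphenyl)silyl]oxy}methyl)-6-(furan-3-yl)hexyl]-1-ethenyl-2,3-dimethyl-6-(2-methylpent-4-en-2-yl)cyclohexan-1-ol | C[C@@H]1CC[C@@H](C(C)(C)CC=C)C(O)(C=C)[C@]1(C)CC[C@H](CCCc1ccoc1)CO[Si](c1ccccc1)(c1ccccc1)C(C)(C)C
F7 | step 11 | (4aS,7R,8R)-8-[(3S)-3-({[tert-butyl(diphenyl)silyl]oxy}methyl)-6-(furan-3-yl)hexyl]-4,4,7,8-tetramethyl-4,4a,5,6,7,8-hexahydronaphthalen-8a(3H)-ol | C[C@@H]1CC[C@@H]2C(O)(C=CCC2(C)C)[C@]1(C)CC[C@H](CCCc1ccoc1)CO[Si](c1ccccc1)(c1ccccc1)C(C)(C)C
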